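**Assumption:** the SMILES is read as (2R,3S,4S,5R)-2,5-bis(4-hydroxy-3-methoxyphenyl)-3,4-bis(hydroxymethyl)oxolane (all-trans, C2-symmetric). Compounds 1, 2 and 4 are catalogue chemicals.

## Retrosynthetic overview

1. Both CH2OH groups come from a C2-symmetric dimethyl oxolane-3,4-dicarboxylate by ester reduction.
2. The oxolane, the only ring in the target, is closed last by an acid-mediated, thermodynamically controlled benzylic C–O closure. The precursor is a 2,3-bis(α-hydroxybenzyl)succinyl unit, which passes through transient γ-lactones.
3. Both benzylic C–C bonds and all four stereocentres come from one two-directional Evans syn-aldol of a succinyl bis[(R)-4-benzyloxazolidinone] with two equivalents of vanillin acetate.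
4. The bis-imide comes from succinyl chloride and (R)-4-benzyl-2-oxazolidinone.

Step 2 is the one step without direct precedent on this exact substrate; steps 3 and 4 follow the known racemic dilactone → oxolane diester → neo-olivil sequence.

## Route

**Step 1**
Reactants: 1, (R)-4-benzyl-2-oxazolidinone (2.1 equiv); 2, succinyl chloride (1.0 equiv)
Product: 3, 1,4-bis[(4R)-4-benzyl-2-oxo-1,3-oxazolidin-3-yl]butane-1,4-dione
Conditions: n-BuLi (2.1 equiv), THF, −78 °C; then 2, −78 → 0 °C
Reagents that add atoms: none (all heavy atoms come from 1 and 2)
Why: Double N-acylation of the lithiated oxazolidinone (Evans imide formation); no new stereocentre is formed and the auxiliary centres are untouched.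

**Step 2**
Reactants: 3; 4, vanillin acetate (4-formyl-2-methoxyphenyl acetate, 2.6 equiv)
Product: 5, (4R,4′R)-3,3′-{(2R,3R)-2,3-bis[(R)-(4-acetoxy-3-methoxyphenyl)(hydroxy)methyl]butanedioyl}bis(4-benzyl-1,3-oxazolidin-2-one)
Conditions: Bu2BOTf (2.4 equiv), i-Pr2NEt (3.0 equiv), CH2Cl2, 0 °C; then 4, −78 → 0 °C; pH 7 buffer/MeOH quench (non-oxidative); crude used directly
Reagents that add atoms: none (all heavy atoms come from 3 and 4)
Why: Two-directional Evans syn-aldol. Each (Z)-boron enolate reacts through a Zimmerman–Traxler chair on the face opposite the benzyl group, so each (R)-auxiliary sets its own α-carbon (R) and carbinol carbon (R), as in the (R)-propionimide/ArCHO → (2R,3R) case. The C2-symmetric product already has the all-trans arrangement of the four future ring carbons. A single wrong aldol event gives a non-C2 diastereomer that is removed later, so the ee of the C2 product is amplified. Partial lactonisation or loss of an aryl acetate at this stage is harmless, because everything converges in step 3.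

**Step 3**
Reactants: 5
Product: 6, dimethyl (2R,3R,4R,5R)-2,5-bis(4-hydroxy-3-methoxyphenyl)oxolane-3,4-dicarboxylate
Conditions: HCl (about 3 M, from AcCl) in MeOH, rt → reflux, 3 h; auxiliary 1 recovered; 6 recrystallised
Reagents that add atoms: methanol, CO (two ester OCH3 groups)
Why: Acid cascade ending in the known methanolic-HCl dilactone → oxolane diester rearrangement. The aryl acetates are methanolysed, and each γ-hydroxy imide lactonises with loss of the auxiliary to give the cis-fused bis-γ-lactone (not isolated). One lactone is then methanolysed, the other benzylic C–O ionises to a p-hydroxybenzyl (quinone-methide-type) cation, the free benzylic OH captures it 5-exo, and Fischer esterification completes the diester. C3 and C4 are α-carbonyl centres that do not ionise and keep the aldol configuration. C2 and C5 ionise reversibly and settle all-trans under thermodynamic control, which is the same configuration the aldol delivered.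

**Step 4**
Reactants: 6
Product: 7, (+)-neoolivil, (2R,3S,4S,5R)-2,5-bis(4-hydroxy-3-methoxyphenyl)-3,4-bis(hydroxymethyl)oxolane
Conditions: LiAlH4 (excess), THF, 0 °C → reflux; Rochelle-salt/sat. NH4Cl work-up (no strong acid)
Reagents that add atoms: none
Why: Hydride reduction of both esters to primary alcohols with no stereocentre touched; the 3,4 descriptors change from R to S only through CIP priorities. The phenols ride through as aluminium phenoxides, and any residual imide or aryl acetate is reduced to the same product. The near-neutral work-up avoids acid-induced benzylic ionisation.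

## Compound list

1 | (R)-4-benzyl-2-oxazolidinone | O=C1N[C@H](Cc2ccccc2)CO1 | starting material
2 | succinyl chloride | O=C(Cl)CCC(Cl)=O | starting material
3 | 1,4-bis[(4R)-4-benzyl-2-oxo-oxazolidin-3-yl]butane-1,4-dione | O=C(CCC(=O)N1[C@H](Cc2ccccc2)COC1=O)N1[C@H](Cc2ccccc2)COC1=O | intermediate
4 | vanillin acetate (4-formyl-2-methoxyphenyl acetate) | CC(=O)Oc1ccc(C=O)cc1OC | starting material
5 | bis-syn-aldol adduct (7R,8R,8′R,7′R) | COc1cc(ccc1OC(C)=O)[C@H](O)[C@H](C(=O)N1[C@H](Cc2ccccc2)COC1=O)[C@@H](C(=O)N1[C@H](Cc2ccccc2)COC1=O)[C@@H](O)c1ccc(OC(C)=O)c(OC)c1 | intermediate
6 | dimethyl (2R,3R,4R,5R)-2,5-bis(4-hydroxy-3-methoxyphenyl)oxolane-3,4-dicarboxylate | COc1cc([C@@H]2O[C@@H](c3ccc(O)c(OC)c3)[C@H](C(=O)OC)[C@H]2C(=O)OC)ccc1O | intermediate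
7 | (+)-neoolivil | COc1cc([C@@H]2O[C@@H](c3ccc(O)c(OC)c3)[C@H](CO)[C@H]2CO)ccc1O | target

## Totals

Total steps: 4. Longest linear sequence: 4.

## Steps most likely to fail, with fallbacks

1. **Step 2, double aldol.** Bis-enolisation may be incomplete, or the mono-aldolate may lactonise before the second aldol, after which the lactone enolate would add with the wrong relative configuration. Fallback: set the trans C3/C4 pair by substrate control instead. Add lithiated 2-(4-benzyloxy-3-methoxyphenyl)-1,3-dithiane to (5S)-5-(d-menthyloxy)-2(5H)-furanone and trap the enolate with O-benzylvanillin (tandem conjugate addition–aldol). Then hydrolyse the dithiane, reduce with LiAlH4 to the tetraol, protect the primary OH groups as esters, close the oxolane with acid and deprotect.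

2. **Step 3, acid cascade.** E1 loss to arylidene succinates, Friedel–Crafts closure to an aryltetralin, or incomplete auxiliary release could compete. Fallback: form the ring at the alcohol oxidation level. Run step 2 with O-benzylvanillin, remove the auxiliaries with LiBH4 to the tetraol, pivaloylate the two primary OH groups, cyclise the 1,4-benzylic diol with BF3·OEt2 at low temperature (still all-trans by thermodynamic control), then remove the pivalates and hydrogenolyse the benzyl ethers.

3. **Step 4, reduction of the free diphenol diester.** Insoluble phenoxide salts could stall the reduction, and the product could be lost to acid-promoted rearrangement on work-up. Fallback: change the protecting-group strategy. O-benzylate 6 (BnBr, K2CO3), reduce the now-soluble diester with LiAlH4, and finish with a brief neutral hydrogenolysis (H2, Pd/C, EtOAc).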